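I began from two rate constants: kT for electrophile + nucleophile giving target, and kO for nucleophile + target giving over-reaction product, a scheme I assumed from the runs below.

| setting | dawn | midnight | north-west | north-east | south |
|---|---|---|---|---|---|
| electrophile | 0.10 M | 0.20 M | 0.10 M | 0.10 M (fed, over 8.0 h) | 0.10 M |
| nucleophile | 0.11 M | 0.11 M | 0.110 M | 0.110 M | 0.110 M (fed, over 8.0 h) |
| free base | 0.15 M | 0.15 M | 0.150 M | 0.150 M | 0.150 M |
| remark | run made earlier | run made earlier | everything together at the start | all else is in the flask from the start; the feed brings no volume worth counting | all else is in the flask from the start; the feed brings no volume worth counting |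
| time |  |  | 10 h | 10 h | 10 h |

| run | time / h | over-reaction product / % | target / % |
|---|---|---|---|
| dawn | 0.833 | 4.1 | 24.1 |
| dawn | 1.50 | 6.7 | 29.7 |
| dawn | 3.00 | 11.2 | 33.0 |
| dawn | 5.00 | 14.6 | 35.1 |
| dawn | 10.0 | 18.4 | 36.3 |
| midnight | 0.250 | 0.8 | 10.2 |
| midnight | 0.417 | 0.6 | 13.8 |
| midnight | 0.833 | 2.0 | 18.9 |
| midnight | 1.50 | 3.0 | 21.3 |
| midnight | 3.00 | 3.1 | 23.8 |

(scatter of a reading: 0.5 percentage points)

* the flask with the highest amount of over-reaction product, in percent of the electrophile charged ("all alike" if they lie within 1.5 percentage points) (north-west / north-east / south / all alike)
* final over-reaction product, as a percentage of the electrophile charged, in north-west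
* final over-reaction product, as a percentage of the electrophile charged, in north-east
* final over-reaction product, as a percentage of the electrophile charged, in south



Both steps consume nucleophile, so in the ratio of their rates nucleophile cancels, and time with it, as for two substrates competing for one catalyst. Let P and O be target and over-reaction product, and x the electrophile left, all as fractions of the charge, with x taken as what P and O do not account for. Per electrophile converted, O then grows at s·P/x. Dawn's stretch from 3.00 h to 10.0 h, where P barely moves, gives ΔO divided by mean P times the change in −ln x, so the selectivity factor, kO over kT, read s = 0.997, a reading that carries the scatter.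

Dawn's last reading had converted 0.0547 M of electrophile and midnight's 0.0538 M, much the same amount on twice the charge. So midnight stood at x = 73.1% and dawn at 45.3%. The ratio s·P/x was 0.325 in midnight, less than the 0.799 in dawn, which is why midnight ends poorer in O. What halted conversion the ratio does not say.

Integrated, the ratio gives a curve: P = (x^s − x)/(1 − s) and O = 1 − x − P. With dawn's s it puts midnight at 3.98% against the reading 3.1%. I expected north-west to repeat dawn's 18.4%. South feeds the nucleophile, which cancels, so I put south on the same curve, at dawn's figure if it converts as far and below that if it converts less. North-east feeds electrophile, so the curve does not apply there; I expected it above the curve, without a figure of my own.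

The forecast named north-east, with 18.5% in north-west, 30% in north-east (range 18% to 40%) and 16% in south, on the ground that “North-east keeps electrophile scarce and nucleophile plentiful”.

North-west ended at 17.5%, south at 13.5% and north-east, the highest, at 20.3%, which is 9.7 percentage points under the forecast.

    acid set free + free base ⇌ salt of the base, settled at all times (K = 7.00 M⁻¹)
    electrophile + nucleophile → acid set free + target (k = 4.90 M⁻¹ h⁻¹)
    nucleophile + target → over-reaction product (k = 4.50 M⁻¹ h⁻¹)
    nucleophile + acid set free ⇌ protonated nucleophile, settled at all times (K = 1100 M⁻¹)
    free base ⇌ dormant form (K = 0.520, k = 0.150 h⁻¹)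

The neighbour is south with 0.066 M of nucleophile, fed the same way, and it kept 67.8% of its electrophile. At that x the curve with s = 0.997 gives O = 5.84%, and the neighbour ended at 5.44%.

The earlier runs and the new flask come from a simulation for substances that don't exist, and the scatter is random.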